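**Assumption:** the target is taken exactly as the given SMILES (cembrane numbering; each half 1R,3S,4S,7E,11S,12S; 15S at the CH half, 15′S at the C–OH half). The antipode named for each chiral catalyst is the one expected to give these centres; its mirror image is used if the sense proves opposite.

## Retrosynthetic overview

1. Target 25 ⇒ reductive C17–C17′ coupling of the α-methylene lactone monomer 22 with its own spiro-epoxide 23 (cobalt-mediated epoxide-opening radical conjugate addition).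
2. 22 ⇒ α-methylenation of macrocyclic lactone 19 ⇐ diimide reduction ⇐ ring-closing metathesis at C13=C14 of vinyl lactone/vinyl epoxide 17.
3. 17 ⇐ organocatalytic iminium epoxidation of enal 15 (C11, C12) ⇐ SeO2 oxidation ⇐ trans-selective vinyl conjugate addition (C1) to dihydropyranone 12.
4. 12 ⇐ acrylate ring-closing metathesis of diol 10 ⇐ chelation-controlled homogeranyl addition (C4) to ketol 3 ⇐ D-proline α-aminoxylation of hex-5-en-2-one (C3, first stereocentre).
5. Ring order: δ-lactone (step 5), oxirane (step 8), 14-membered carbocycle (step 10), spiro-oxirane (step 13); the dimer bond is made last.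

## Route

Step 1
Reactants: 1 hex-5-en-2-one
Product: 3 (S)-3-hydroxyhex-5-en-2-one, via α-anilinooxy ketone 2 (not isolated)
Conditions: D-proline (20 mol%), PhNO (slow addition), 1 (3 equiv), DMSO, rt; then CuSO4·5H2O (30 mol%), MeOH, 0 °C
Reagents that add atoms: nitrosobenzene, O=Nc1ccccc1
Why: Proline enamine catalysis (α-aminoxylation, O-selective nitroso aldol) oxygenates the more substituted enamine at C3 through the acid-directed transition state (D-proline gives 3S), and CuSO4-catalysed N–O cleavage frees the ketol without touching the stereocentre.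

Step 2
Reactants: 4 geranyl bromide; 5 thioanisole
Product: 7 (E)-(4,8-dimethylnona-3,7-dien-1-yl)(phenyl)sulfane, via (phenylthio)methyllithium 6 (not isolated)
Conditions: 5, n-BuLi, DABCO, THF, 0 °C; then 4, −78 °C to rt
Reagents that add atoms: none
Why: SN2 alkylation of the sulfur-stabilised carbanion at the primary allylic bromide (one-carbon homologation of the Corey–Jautelat type) leaves the E-olefin untouched and creates no stereocentre.

Step 3
Reactants: 7 (E)-(4,8-dimethylnona-3,7-dien-1-yl)(phenyl)sulfane; 3 (S)-3-hydroxyhex-5-en-2-one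
Product: 10 (4S,5S,8E)-5,9,13-trimethyltetradeca-1,8,12-triene-4,5-diol, via homogeranyllithium 8 (not isolated), via homogeranylmagnesium bromide 9 (not isolated)
Conditions: 7 (1.6 equiv), lithium 4,4′-di-tert-butylbiphenylide, THF, −78 °C; MgBr2·OEt2; then 3 (pre-mixed with i-PrMgCl, 1.0 equiv, THF, −78 °C), −78 to −30 °C; aq NH4Cl
Reagents that add atoms: none
Why: Reductive lithiation of the C–S bond and transmetalation give a Grignard reagent that adds to the five-membered magnesium chelate of the α-alkoxido ketone from the C3–H face (Cram chelate control), setting C4 (S) syn to C3.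

Step 4
Reactants: 10 (4S,5S,8E)-5,9,13-trimethyltetradeca-1,8,12-triene-4,5-diol
Product: 11 (4S,5S,8E)-5-hydroxy-5,9,13-trimethyltetradeca-1,8,12-trien-4-yl acrylate
Conditions: CH2=CHCOCl (1.1 equiv), Et3N, CH2Cl2, −78 to 0 °C
Reagents that add atoms: acryloyl chloride, C=CC(=O)Cl
Why: Nucleophilic acyl substitution acylates the secondary hydroxyl far faster than the hindered tertiary one, and no stereocentre changes.

Step 5
Reactants: 11 (4S,5S,8E)-5-hydroxy-5,9,13-trimethyltetradeca-1,8,12-trien-4-yl acrylate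
Product: 12 (6S)-6-[(2S,5E)-2-hydroxy-6,10-dimethylundeca-5,9-dien-2-yl]-5,6-dihydro-2H-pyran-2-one
Conditions: first-generation Grubbs catalyst (10 mol%), Ti(Oi-Pr)4 (0.3 equiv), CH2Cl2 (5 mM), 40 °C
Reagents that add atoms: none
Why: Ring-closing metathesis of the acrylate with the terminal olefin closes the six-membered unsaturated lactone, and the trisubstituted olefins are inert to this catalyst.

Step 6
Reactants: 12 (6S)-6-[(2S,5E)-2-hydroxy-6,10-dimethylundeca-5,9-dien-2-yl]-5,6-dihydro-2H-pyran-2-one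
Product: 13 (4R,6S)-6-[(2S,5E)-2-hydroxy-6,10-dimethylundeca-5,9-dien-2-yl]-4-vinyltetrahydro-2H-pyran-2-one
Conditions: CH2=CHMgBr (3 equiv), CuI (20 mol%), THF, −78 to −40 °C; aq NH4Cl
Reagents that add atoms: vinylmagnesium bromide, C=C[Mg]Br
Why: Copper-catalysed conjugate addition delivers the vinyl group axially to the half-chair enoate, anti to the pseudo-equatorial C3 substituent, giving the 1,3-trans lactone and setting C1 (R).

Step 7
Reactants: 13 (4R,6S)-6-[(2S,5E)-2-hydroxy-6,10-dimethylundeca-5,9-dien-2-yl]-4-vinyltetrahydro-2H-pyran-2-one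
Product: 15 (2E,6E,10S)-10-hydroxy-2,6-dimethyl-10-[(2S,4R)-6-oxo-4-vinyltetrahydro-2H-pyran-2-yl]undeca-2,6-dienal, via allylic alcohol 14 (not isolated)
Conditions: SeO2 (0.3 equiv), t-BuOOH, salicylic acid (10 mol%), CH2Cl2, rt; then MnO2, CH2Cl2, rt
Reagents that add atoms: tert-butyl hydroperoxide, CC(C)(C)OO
Why: SeO2-catalysed allylic oxidation (ene reaction then 2,3-shift) selects the E-methyl of the terminal trisubstituted olefin, and MnO2 oxidises only the resulting primary allylic alcohol.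

Step 8
Reactants: 15 (2E,6E,10S)-10-hydroxy-2,6-dimethyl-10-[(2S,4R)-6-oxo-4-vinyltetrahydro-2H-pyran-2-yl]undeca-2,6-dienal
Product: 16 (2R,3S)-3-{(3E,7S)-7-hydroxy-3-methyl-7-[(2S,4R)-6-oxo-4-vinyltetrahydro-2H-pyran-2-yl]oct-3-en-1-yl}-2-methyloxirane-2-carbaldehyde
Conditions: 9-amino-9-deoxy-epi-quinine (10 mol%), (R)-TRIP (20 mol%), 50% aq H2O2, THF, 40 °C
Reagents that add atoms: hydrogen peroxide, OO
Why: Iminium-ion-catalysed nucleophilic epoxidation (conjugate addition of H2O2, then enamine ring closure) occurs only at the enal, and the chiral primary amine/phosphate ion pair sets C11 (S) and C12 independently of the remote centres.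

Step 9
Reactants: 16 (2R,3S)-3-{(3E,7S)-7-hydroxy-3-methyl-7-[(2S,4R)-6-oxo-4-vinyltetrahydro-2H-pyran-2-yl]oct-3-en-1-yl}-2-methyloxirane-2-carbaldehyde
Product: 17 (4R,6S)-6-{(2S,5E)-2-hydroxy-6-methyl-8-[(2S,3S)-3-methyl-3-vinyloxiran-2-yl]oct-5-en-2-yl}-4-vinyltetrahydro-2H-pyran-2-one
Conditions: Ph3PCH3Br, KN(SiMe3)2, THF, 0 °C; then 16, −78 to 0 °C
Reagents that add atoms: methyltriphenylphosphonium bromide, C[P+](c1ccccc1)(c1ccccc1)c1ccccc1.[Br-]
Why: Wittig methylenation of the non-enolisable epoxy aldehyde gives the vinyl epoxide without touching the epoxide or the lactone.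

Step 10
Reactants: 17 (4R,6S)-6-{(2S,5E)-2-hydroxy-6-methyl-8-[(2S,3S)-3-methyl-3-vinyloxiran-2-yl]oct-5-en-2-yl}-4-vinyltetrahydro-2H-pyran-2-one
Product: 18 (1R,3S,4S,7E,11S,12S)-11,12-epoxy-4-hydroxy-17-norcembra-7,13-dien-16,3-olide (C13=C14 as E/Z mixture)
Conditions: second-generation Hoveyda–Grubbs catalyst (10 mol%), 1,4-benzoquinone (20 mol%), toluene (1 mM), 80 °C
Reagents that add atoms: none
Why: Ring-closing metathesis of the two monosubstituted olefins closes the 14-membered ring at C13=C14, and the trisubstituted C7=C8 olefin cannot compete because a six-membered closure onto it would need a trans-fused epoxide.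

Step 11
Reactants: 18 (1R,3S,4S,7E,11S,12S)-11,12-epoxy-4-hydroxy-17-norcembra-7,13-dien-16,3-olide
Product: 19 (1R,3S,4S,7E,11S,12S)-11,12-epoxy-4-hydroxy-17-norcembr-7-en-16,3-olide
Conditions: 2-nitrobenzenesulfonylhydrazide, Et3N, CH2Cl2, rt
Reagents that add atoms: none
Why: Diimide (concerted syn hydrogen transfer) reduces the 1,2-disubstituted C13=C14 olefin much faster than the trisubstituted C7=C8 olefin and leaves the allylic epoxide and the lactone intact.

Step 12
Reactants: 19 (1R,3S,4S,7E,11S,12S)-11,12-epoxy-4-hydroxy-17-norcembr-7-en-16,3-olide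
Product: 22 (1R,3S,4S,7E,11S,12S)-11,12-epoxy-4-hydroxycembra-7,15(17)-dien-16,3-olide, via Mannich base 20 (not isolated), via trimethylammonium iodide 21 (not isolated)
Conditions: LiN(i-Pr)2 (2.3 equiv), THF, −78 °C; CH2=NMe2+ I−, −78 to 0 °C; then MeI, MeOH, rt; then aq NaHCO3, CH2Cl2
Reagents that add atoms: Eschenmoser's salt (dimethylmethyleneammonium iodide), C=[N+](C)C.[I-]
Why: Mannich reaction of the lactone enolate, N-methylation and E1cB elimination (α-methylenation) install the exocyclic methylene without affecting any stereocentre.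

Step 13
Reactants: 22 (1R,3S,4S,7E,11S,12S)-11,12-epoxy-4-hydroxycembra-7,15(17)-dien-16,3-olide
Product: 23 (1R,3S,4S,7E,11S,12S,15R)-11,12:15,17-diepoxy-4-hydroxycembr-7-en-16,3-olide
Conditions: t-BuOOH, LiN(SiMe3)2, THF, −78 to −20 °C
Reagents that add atoms: tert-butyl hydroperoxide, CC(C)(C)OO
Why: Weitz–Scheffer nucleophilic epoxidation adds t-BuOOLi to the exocyclic methylene and the enolate closes onto oxygen on the lactone face anti to C14, giving the spiro-epoxide with the C15 configuration needed for C15′–OH while the electron-rich C7=C8 olefin is not attacked.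

Step 14
Reactants: 23 (1R,3S,4S,7E,11S,12S,15R)-11,12:15,17-diepoxy-4-hydroxycembr-7-en-16,3-olide; 22 (1R,3S,4S,7E,11S,12S)-11,12-epoxy-4-hydroxycembra-7,15(17)-dien-16,3-olide
Product: 25 CNP0186476.4, via C15-epimeric dimer 24 (not isolated)
Conditions: 23 (1.0 equiv), 22 (1.3 equiv), cyanocobalamin (C63H88CoN14O14P, 10 mol%), Zn, NH4Cl, DMF/MeOH, blue LEDs, rt; then DBU (0.3 equiv), CH2Cl2, rt
Reagents that add atoms: none
Why: Proposed new method: Zn reduces cyanocobalamin to monovalent cobalt, which opens the spiro-epoxide of 23 by SN2 attack at the unhindered exocyclic CH2 (the trisubstituted ring epoxides are too hindered); visible-light homolysis of the 2-hydroxyalkyl–cobalt bond releases the primary C17′ radical, which adds to the exocyclic methylene of 22 to form the C17–C17′ bond; the α-lactone radical is reduced and protonated, C15′ keeps the epoxide-derived configuration, and DBU equilibrates C15 to the isomer with the side chain anti to C14 (15S); the closest known reaction types are vitamin-B12/Zn photochemical Giese additions of alkyl halides and cobalt-controlled opening of epoxides at the less hindered carbon in cross-electrophile coupling, neither shown for glycidic-lactone spiro-epoxides or α-methylene lactone acceptors.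

## Compound list

1 | hex-5-en-2-one | CC(=O)CCC=C | starting material
2 | (S)-3-(phenylaminooxy)hex-5-en-2-one | CC(=O)[C@@H](ONc1ccccc1)CC=C | intermediate
3 | (S)-3-hydroxyhex-5-en-2-one | CC(=O)[C@@H](O)CC=C | intermediate
4 | geranyl bromide, (E)-1-bromo-3,7-dimethylocta-2,6-diene | CC(C)=CCC/C(C)=C/CBr | starting material
5 | thioanisole | CSc1ccccc1 | starting material
6 | (phenylthio)methyllithium | [Li]CSc1ccccc1 | intermediate
7 | (E)-(4,8-dimethylnona-3,7-dien-1-yl)(phenyl)sulfane | CC(C)=CCC/C(C)=C/CCSc1ccccc1 | intermediate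
8 | (E)-(4,8-dimethylnona-3,7-dien-1-yl)lithium | CC(C)=CCC/C(C)=C/CC[Li] | intermediate
9 | (E)-(4,8-dimethylnona-3,7-dien-1-yl)magnesium bromide | CC(C)=CCC/C(C)=C/CC[Mg]Br | intermediate
10 | (4S,5S,8E)-5,9,13-trimethyltetradeca-1,8,12-triene-4,5-diol | C=CC[C@H](O)[C@@](C)(O)CC/C=C(C)/CCC=C(C)C | intermediate
11 | (4S,5S,8E)-5-hydroxy-5,9,13-trimethyltetradeca-1,8,12-trien-4-yl acrylate | C=CC[C@H](OC(=O)C=C)[C@@](C)(O)CC/C=C(C)/CCC=C(C)C | intermediate
12 | (6S)-6-[(2S,5E)-2-hydroxy-6,10-dimethylundeca-5,9-dien-2-yl]-5,6-dihydro-2H-pyran-2-one | O=C1C=CC[C@H](O1)[C@@](C)(O)CC/C=C(C)/CCC=C(C)C | intermediate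
13 | (4R,6S)-6-[(2S,5E)-2-hydroxy-6,10-dimethylundeca-5,9-dien-2-yl]-4-vinyltetrahydro-2H-pyran-2-one | O=C1C[C@H](C=C)C[C@H](O1)[C@@](C)(O)CC/C=C(C)/CCC=C(C)C | intermediate
14 | (4R,6S)-6-[(2S,5E,9E)-2,11-dihydroxy-6,10-dimethylundeca-5,9-dien-2-yl]-4-vinyltetrahydro-2H-pyran-2-one | O=C1C[C@H](C=C)C[C@H](O1)[C@@](C)(O)CC/C=C(C)/CC/C=C(C)/CO | intermediate
15 | (2E,6E,10S)-10-hydroxy-2,6-dimethyl-10-[(2S,4R)-6-oxo-4-vinyltetrahydro-2H-pyran-2-yl]undeca-2,6-dienal | O=C1C[C@H](C=C)C[C@H](O1)[C@@](C)(O)CC/C=C(C)/CC/C=C(C)/C=O | intermediate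
16 | (2R,3S)-3-{(3E,7S)-7-hydroxy-3-methyl-7-[(2S,4R)-6-oxo-4-vinyltetrahydro-2H-pyran-2-yl]oct-3-en-1-yl}-2-methyloxirane-2-carbaldehyde | O=C1C[C@H](C=C)C[C@H](O1)[C@@](C)(O)CC/C=C(C)/CC[C@@H]1O[C@@]1(C)C=O | intermediate
17 | (4R,6S)-6-{(2S,5E)-2-hydroxy-6-methyl-8-[(2S,3S)-3-methyl-3-vinyloxiran-2-yl]oct-5-en-2-yl}-4-vinyltetrahydro-2H-pyran-2-one | O=C1C[C@H](C=C)C[C@H](O1)[C@@](C)(O)CC/C=C(C)/CC[C@@H]1O[C@@]1(C)C=C | intermediate
18 | (1R,3S,4S,7E,11S,12S)-11,12-epoxy-4-hydroxy-17-norcembra-7,13-dien-16,3-olide (C13=C14 E/Z mixture) | C/C1=C\CC[C@](C)(O)[C@@H]2C[C@@H](C=C[C@]3(C)O[C@H]3CC1)CC(=O)O2 | intermediate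
19 | (1R,3S,4S,7E,11S,12S)-11,12-epoxy-4-hydroxy-17-norcembr-7-en-16,3-olide | C/C1=C\CC[C@](C)(O)[C@@H]2C[C@@H](CC[C@]3(C)O[C@H]3CC1)CC(=O)O2 | intermediate
20 | 15-(dimethylaminomethyl) derivative of 19 (C15 epimers) | C/C1=C\CC[C@](C)(O)[C@@H]2C[C@@H](CC[C@]3(C)O[C@H]3CC1)C(CN(C)C)C(=O)O2 | intermediate
21 | 15-(trimethylammoniomethyl) derivative of 19, iodide (C15 epimers) | C/C1=C\CC[C@](C)(O)[C@@H]2C[C@@H](CC[C@]3(C)O[C@H]3CC1)C(C[N+](C)(C)C)C(=O)O2.[I-] | intermediate
22 | (1R,3S,4S,7E,11S,12S)-11,12-epoxy-4-hydroxycembra-7,15(17)-dien-16,3-olide (α-methylene lactone monomer, sinularin skeleton) | C/C1=C\CC[C@](C)(O)[C@@H]2C[C@@H](CC[C@]3(C)O[C@H]3CC1)C(=C)C(=O)O2 | intermediate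
23 | (1R,3S,4S,7E,11S,12S,15R)-11,12:15,17-diepoxy-4-hydroxycembr-7-en-16,3-olide (spiro-epoxide, epoxide O anti to C14) | C1O[C@@]12C(=O)O[C@H]3C[C@H]2CC[C@]4(C)O[C@H]4CC/C(C)=C/CC[C@]3(C)O | intermediate
24 | C15-epimer (15R) of 25 | C/C1=C\CC[C@](C)(O)[C@@H]2C[C@@H](CC[C@]3(C)O[C@H]3CC1)[C@@H](CC[C@@]1(O)C(=O)O[C@H]3C[C@H]1CC[C@]1(C)O[C@H]1CC/C(C)=C/CC[C@]3(C)O)C(=O)O2 | intermediate
25 | CNP0186476.4 (15S half linked C17–C17′ to the 15′S-hydroxy half) | C/C1=C\CC[C@](C)(O)[C@@H]2C[C@@H](CC[C@]3(C)O[C@H]3CC1)[C@H](CC[C@@]1(O)C(=O)O[C@H]3C[C@H]1CC[C@]1(C)O[C@H]1CC/C(C)=C/CC[C@]3(C)O)C(=O)O2 | target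

## Step count and risks

Total step count: 14. Longest linear sequence: 13 steps (geranyl bromide 4 through steps 2–14).

**Step 14 (the proposed new coupling).** Monovalent cobalt may add directly to the acceptor 22, the other epoxides may be reduced, and the C15 outcome rests on DBU equilibration of 24 to 25, which is not proven to favour 25. The fallback uses known chemistry and sets out from 22 alone. An N-heterocyclic carbene (1,3,4-triphenyl-1,2,4-triazol-5-ylidene, 10 mol%, 1,4-dioxane, 80 °C) effects the known tail-to-tail umpolung dimerisation of α-methylene lactones to the dehydro-dimer F1, in which one half is the saturated 15S lactone and the other an E-alkylidene lactone. Mukaiyama-type hydrogen-atom-transfer hydroxylation of the conjugated alkylidene lactone (Mn(dpm)3 10 mol%, PhSiH3, O2, i-PrOH/CH2Cl2, 0 °C) gives the C15′ hydroperoxide F2, with O2 captured anti to C14′. P(OEt)3 reduces F2, and the route is rejoined at 25.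

**Step 10 (macrocyclic ring-closing metathesis).** The vinyl group on the fully substituted epoxide carbon is hindered, so catalyst loading there may be slow and oligomers may form. The fallback is relay ring-closing metathesis. It sets out from 16, which is treated with the ylide from (hex-5-en-1-yl)triphenylphosphonium bromide and KN(SiMe3)2 to give the relay triene F3. The second-generation Grubbs catalyst initiates at the unhindered terminal olefin of F3, expels cyclopentene to place ruthenium on C13, and closes onto the C1 vinyl group. The route is rejoined at 18.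

**Step 8 (organocatalytic epoxidation of the advanced α-branched enal).** Conversion or diastereoselectivity may be poor on this substrate. The fallback sets out from allylic alcohol 14, which is then isolated after the SeO2 stage instead of being oxidised. Sharpless asymmetric epoxidation (Ti(Oi-Pr)4, L-(+)-diethyl tartrate, t-BuOOH, 4 Å sieves, CH2Cl2, −20 °C) gives the (11S,12S) epoxy alcohol F4. Dess–Martin oxidation of F4 rejoins the route at 16.

## Further compounds

F1 | step 14 | dehydro-dimer: 15S saturated half linked through C17H2–C17′H= to the E-alkylidene lactone half | C/C1=C\CC[C@](C)(O)[C@@H]2C[C@@H](CC[C@]3(C)O[C@H]3CC1)[C@H](C/C=C1/C(=O)O[C@H]3C[C@H]1CC[C@]1(C)O[C@H]1CC/C(C)=C/CC[C@]3(C)O)C(=O)O2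
F2 | step 14 | C15′ hydroperoxide of 25 | C/C1=C\CC[C@](C)(O)[C@@H]2C[C@@H](CC[C@]3(C)O[C@H]3CC1)[C@H](CC[C@@]1(OO)C(=O)O[C@H]3C[C@H]1CC[C@]1(C)O[C@H]1CC/C(C)=C/CC[C@]3(C)O)C(=O)O2
F3 | step 10 | relay triene: 17 with the epoxide vinyl group replaced by (Z)-hepta-1,6-dien-1-yl | O=C1C[C@H](C=C)C[C@H](O1)[C@@](C)(O)CC/C=C(C)/CC[C@@H]1O[C@@]1(C)/C=C\CCCC=C
F4 | step 8 | (11S,12S) epoxy alcohol: 16 with CH2OH in place of CHO | O=C1C[C@H](C=C)C[C@H](O1)[C@@](C)(O)CC/C=C(C)/CC[C@@H]1O[C@@]1(C)CO
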